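**Plan**

- Retrosynthesis: remove the two tigloyl esters (C3–O and C7–O), cut C1–C7 (Morita–Baylis–Hillman), take back the C1=C2 unsaturation, mask the C6 carbonyl as a dithiane, then open the only ring at C4–C5 to an acyclic 6-alkenal.
- Feature used: in the cyclohexenone ring, C4 (isopropyl) is bonded to C5 (the carbinol next to the C6 carbonyl), with C3, C4 and C5 a contiguous triad. This 2-isopropylcyclohexanol unit is what a type I carbonyl-ene closure of an isopropylidene-terminated 6-alkenal delivers.
- Forward: the chain is joined at C2–C3 (vinyl Grignard on 3-methylbut-2-enal) and at C6–C1 (Michael addition of a dithiane ester); the ring closes in one carbonyl-ene step; the enone, C7 and the two esters follow.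
- Stereochemistry: CBS reduction sets C3 as (R); the ene chair, with all three substituents equatorial, relays it to C4 and C5; C3 is then inverted to the axial carbinol cis to isopropyl by oxidation and L-Selectride reduction under control of C4.

Key step: step 7

Remark (numbering): ring atoms carry the target locants throughout. C1 bears the CH2O carbon (C7), C2 is the vinylic CH, C3 and C5 are the carbinol carbons flanking C4 (isopropyl, methine C8), and C6 is the carbonyl carbon.

Remark (assumption on the chemistry): in the ene transition state the C3 silyloxy group is taken to be equatorial, because an axial one would lie almost in the alkene plane against the cis methyl group (allylic 1,3-strain). The closure is therefore planned to give the 3,4-trans-4,5-trans triad, and C3 is corrected afterwards through its ketone.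

**Route**

Step 1
Reactants: 1 3-methylbut-2-enal; 2 vinylmagnesium bromide
Product: 3 rac-5-methylhexa-1,4-dien-3-ol
Conditions: THF, −78 → 0 °C
Reagents that add atoms: none
Why: 1,2-addition of the vinyl Grignard reagent to the enal (conjugate addition is blocked by the β,β-dimethyl terminus) should give the bis-allylic alcohol, whose racemic carbinol centre disappears in step 2.

Step 2
Reactants: 3 rac-5-methylhexa-1,4-dien-3-ol
Product: 4 5-methylhexa-1,4-dien-3-one
Conditions: activated MnO2 (excess), CH2Cl2, rt
Reagents that add atoms: none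
Why: allylic oxidation with activated MnO2 is neutral and selective for the doubly allylic alcohol, and the polymerisable divinyl ketone is kept in solution and used at once.

Step 3
Reactants: 5 ethyl 1,3-dithiane-2-carboxylate; 4 5-methylhexa-1,4-dien-3-one
Product: 6 ethyl 2-(5-methyl-3-oxohex-4-en-1-yl)-1,3-dithiane-2-carboxylate
Conditions: t-BuOK (0.1 equiv), THF, −20 °C, slow addition of 4; AcOH
Reagents that add atoms: none
Why: Michael addition in which the soft carbanion of 5, stabilised by two sulfur atoms and the ester, should add to the unsubstituted vinyl terminus only (the β,β-dimethyl terminus is too hindered), and catalytic base suffices because the product enolate deprotonates the next molecule of 5.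

Step 4
Reactants: 6 ethyl 2-(5-methyl-3-oxohex-4-en-1-yl)-1,3-dithiane-2-carboxylate
Product: 7 ethyl 2-[(3R)-3-hydroxy-5-methylhex-4-en-1-yl]-1,3-dithiane-2-carboxylate
Conditions: (S)-2-methyl-CBS-oxazaborolidine (0.2 equiv), catecholborane, toluene, −78 °C; MeOH, aq. NaHCO3
Reagents that add atoms: none
Why: Corey–Bakshi–Shibata reduction in which, with the alkenyl group as the larger ketone substituent, the (S)-oxazaborolidine should deliver hydride to the face that gives the (3R)-allylic alcohol, while catecholborane at −78 °C reduces neither the ester nor the alkene and tolerates the dithiane.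

Step 5
Reactants: 7 ethyl 2-[(3R)-3-hydroxy-5-methylhex-4-en-1-yl]-1,3-dithiane-2-carboxylate
Product: 8 ethyl 2-[(3R)-5-methyl-3-(triethylsilyloxy)hex-4-en-1-yl]-1,3-dithiane-2-carboxylate
Conditions: TESCl, imidazole, DMF, 0 °C
Reagents that add atoms: chlorotriethylsilane, CC[Si](Cl)(CC)CC
Why: standard imidazole-promoted silylation, carried out at once so that the δ-hydroxy ester cannot lactonise, with the triethylsilyl group chosen because it can later be removed beside a TBS ether.

Step 6
Reactants: 8 ethyl 2-[(3R)-5-methyl-3-(triethylsilyloxy)hex-4-en-1-yl]-1,3-dithiane-2-carboxylate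
Product: 9 2-[(3R)-5-methyl-3-(triethylsilyloxy)hex-4-en-1-yl]-1,3-dithiane-2-carbaldehyde
Conditions: DIBAL-H (1.1 equiv), CH2Cl2, −78 °C; MeOH, aq. Rochelle salt
Reagents that add atoms: none
Why: DIBAL-H partial reduction of the ester at −78 °C, where the aluminium hemiacetal, stabilised by the two α-sulfur atoms, should persist until work-up and then release the non-enolisable aldehyde.

Step 7
Reactants: 9 2-[(3R)-5-methyl-3-(triethylsilyloxy)hex-4-en-1-yl]-1,3-dithiane-2-carbaldehyde
Product: 10 (7R,8R,9R)-8-(prop-1-en-2-yl)-9-(triethylsilyloxy)-1,5-dithiaspiro[5.5]undecan-7-ol (target locants 5R,4R,3R; all three substituents equatorial)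
Conditions: Me2AlCl (1.5 equiv), CH2Cl2, −78 → −40 °C; aq. NaHCO3
Reagents that add atoms: none
Why: Me2AlCl binds the non-enolisable aldehyde, alkene carbon C4 bonds to carbonyl carbon C5 and a hydrogen of a C8 methyl group passes to oxygen in a concerted, asynchronous ene process (at the limit through a short-lived tertiary C8 cation), leaving the isopropenyl group; the closest known reaction is the Lewis-acid type I intramolecular carbonyl-ene cyclisation of 6-alkenals with an isopropylidene terminus (citronellal to isopulegol). The cyclohexane ring closes through a chair by 6-exo-trig attack on the carbonyl carbon, with both π bonds exocyclic to the new ring and the geminal substitution at C6 favouring closure (Thorpe–Ingold effect). C4 and C5 are set relative to each other by this chair, in which the isopropylidene unit and the aluminium-bound carbonyl oxygen are both equatorial, hence trans. Both are set relative to C3 by allylic 1,3-strain: the C3–H bond, not the silyloxy group, takes the position near the alkene plane facing the cis methyl group, so the silyloxy group stays equatorial and ends trans to isopropenyl. The step needs activation of the aldehyde in preference to the allylic silyl ether and the sulfur atoms, and clean ene termination; the oxophilic, monodentate Me2AlCl at low temperature, which also removes protons as methane, and the bulky, weakly basic silyl ether should secure this. Isomers from the minor chair are diastereomers and are removed by chromatography here, so that the later oxidation at C3 cannot lower the enantiomeric purity.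

Step 8
Reactants: 10 (7R,8R,9R)-8-(prop-1-en-2-yl)-9-(triethylsilyloxy)-1,5-dithiaspiro[5.5]undecan-7-ol
Product: 11 (7R,8S,9R)-7-(tert-butyldimethylsilyloxy)-8-(prop-1-en-2-yl)-9-(triethylsilyloxy)-1,5-dithiaspiro[5.5]undecane
Conditions: TBSOTf, 2,6-lutidine, CH2Cl2, −40 → 0 °C
Reagents that add atoms: tert-butyldimethylsilyl trifluoromethanesulfonate, CC(C)(C)[Si](C)(C)OS(=O)(=O)C(F)(F)F
Why: silyl triflate/lutidine silylation is forceful enough for the hindered secondary C5 alcohol yet leaves the triethylsilyl ether, the alkene and the dithiane untouched, and the TBS group stays until the last step.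

Step 9
Reactants: 11 (7R,8S,9R)-7-(tert-butyldimethylsilyloxy)-8-(prop-1-en-2-yl)-9-(triethylsilyloxy)-1,5-dithiaspiro[5.5]undecane
Product: 12 (7R,8S,9R)-7-(tert-butyldimethylsilyloxy)-8-isopropyl-9-(triethylsilyloxy)-1,5-dithiaspiro[5.5]undecane
Conditions: 2-nitrobenzenesulfonylhydrazide (NBSH, excess, in portions), Et3N, CH2Cl2, rt
Reagents that add atoms: none
Why: diimide reduction, in which diimide generated from NBSH transfers two hydrogens concertedly to the 1,1-disubstituted alkene and, unlike Pd or Pt catalysts, is not poisoned by the dithiane; no stereocentre is formed, and the alkene must be saturated before C3 is oxidised so that no β,γ-unsaturated ketone able to move into conjugation can arise.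

Step 10
Reactants: 12 (7R,8S,9R)-7-(tert-butyldimethylsilyloxy)-8-isopropyl-9-(triethylsilyloxy)-1,5-dithiaspiro[5.5]undecane
Product: 13 (7R,8S,9R)-7-(tert-butyldimethylsilyloxy)-8-isopropyl-1,5-dithiaspiro[5.5]undecan-9-ol
Conditions: PPTS (0.2 equiv), MeOH/CH2Cl2 (1:1), 0 °C → rt
Reagents that add atoms: none
Why: acid-catalysed methanolysis should remove the less hindered and much more labile secondary triethylsilyl ether while the neopentyl-type TBS ether and the dithiane stay.

Step 11
Reactants: 13 (7R,8S,9R)-7-(tert-butyldimethylsilyloxy)-8-isopropyl-1,5-dithiaspiro[5.5]undecan-9-ol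
Product: 14 (7R,8R)-7-(tert-butyldimethylsilyloxy)-8-isopropyl-1,5-dithiaspiro[5.5]undecan-9-one
Conditions: Dess–Martin periodinane, CH2Cl2, 0 °C → rt
Reagents that add atoms: none
Why: Dess–Martin oxidation under near-neutral conditions should give the ketone without β-elimination of the C5 silyloxy group, and C4 is not at risk because its isopropyl group already sits in the stable equatorial position.

Step 12
Reactants: 14 (7R,8R)-7-(tert-butyldimethylsilyloxy)-8-isopropyl-1,5-dithiaspiro[5.5]undecan-9-one
Product: 15 (7R,8S,9S)-7-(tert-butyldimethylsilyloxy)-8-isopropyl-1,5-dithiaspiro[5.5]undecan-9-ol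
Conditions: L-Selectride, THF, −78 °C; H2O (no peroxide work-up)
Reagents that add atoms: none
Why: substrate-controlled hydride reduction in which the bulky tri-sec-butylborohydride attacks the menthone-type ketone from the equatorial direction (the axial path is blocked by the axial hydrogens on C1 and C5), which should give the axial (3S) alcohol cis to the isopropyl group, as known for menthone going to neomenthol, while the non-oxidative work-up spares the dithiane.

Step 13
Reactants: 15 (7R,8S,9S)-7-(tert-butyldimethylsilyloxy)-8-isopropyl-1,5-dithiaspiro[5.5]undecan-9-ol; 16 tigloyl chloride [(2E)-2-methylbut-2-enoyl chloride]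
Product: 17 (7R,8S,9S)-7-(tert-butyldimethylsilyloxy)-8-isopropyl-1,5-dithiaspiro[5.5]undecan-9-yl (2E)-2-methylbut-2-enoate
Conditions: pyridine, DMAP (0.2 equiv), CH2Cl2, 0 → 40 °C
Reagents that add atoms: none
Why: DMAP-catalysed acylation of the hindered axial alcohol with the acid chloride, with pyridine instead of a trialkylamine so that the tigloyl group is not deconjugated through a vinylketene; the ester also protects C3 for the rest of the route.

Step 14
Reactants: 17 (7R,8S,9S)-7-(tert-butyldimethylsilyloxy)-8-isopropyl-1,5-dithiaspiro[5.5]undecan-9-yl (2E)-2-methylbut-2-enoate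
Product: 18 (1S,2S,3R)-3-(tert-butyldimethylsilyloxy)-2-isopropyl-4-oxocyclohexyl (2E)-2-methylbut-2-enoate
Conditions: MeI (excess), CaCO3, MeCN/H2O (9:1), 45 °C
Reagents that add atoms: water, O
Why: alkylative thioacetal hydrolysis in which S-methylation turns sulfur into a leaving group and water delivers the C6 ketone, while CaCO3 buffers the HI formed so that the TBS ether and the ester survive.

Step 15
Reactants: 18 (1S,2S,3R)-3-(tert-butyldimethylsilyloxy)-2-isopropyl-4-oxocyclohexyl (2E)-2-methylbut-2-enoate
Product: 19 (1S,5R,6S)-5-(tert-butyldimethylsilyloxy)-6-isopropyl-4-(trimethylsilyloxy)cyclohex-3-en-1-yl (2E)-2-methylbut-2-enoate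
Conditions: LiHMDS, TMSCl, THF, −78 °C
Reagents that add atoms: chlorotrimethylsilane, C[Si](C)(C)Cl
Why: kinetic enolisation with LiHMDS in the presence of TMSCl should remove a proton from the C1 methylene rather than from the hindered C5 methine next to the silyloxy group, and at −78 °C it outruns γ-deprotonation of the tiglate.

Step 16
Reactants: 19 (1S,5R,6S)-5-(tert-butyldimethylsilyloxy)-6-isopropyl-4-(trimethylsilyloxy)cyclohex-3-en-1-yl (2E)-2-methylbut-2-enoate
Product: 20 (1S,5R,6S)-5-(tert-butyldimethylsilyloxy)-6-isopropyl-4-oxocyclohex-2-en-1-yl (2E)-2-methylbut-2-enoate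
Conditions: Pd(OAc)2 (1.1 equiv), MeCN, rt
Reagents that add atoms: none
Why: Saegusa–Ito oxidation, in which the palladium(II) enolate formed from the enol silane undergoes β-hydride elimination toward C2 and so places the double bond at C1=C2 regiospecifically.

Step 17
Reactants: 20 (1S,5R,6S)-5-(tert-butyldimethylsilyloxy)-6-isopropyl-4-oxocyclohex-2-en-1-yl (2E)-2-methylbut-2-enoate
Product: 21 (1S,5R,6S)-5-(tert-butyldimethylsilyloxy)-3-(hydroxymethyl)-6-isopropyl-4-oxocyclohex-2-en-1-yl (2E)-2-methylbut-2-enoate
Conditions: 37% aq. formaldehyde, DMAP (0.3 equiv), THF/H2O, rt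
Reagents that add atoms: formaldehyde, C=O
Why: Morita–Baylis–Hillman reaction in which DMAP adds reversibly at C2, the resulting enolate at C1 captures formaldehyde and loss of the catalyst restores the enone, as established for 4-oxygenated cyclohex-2-enones; no stereocentre is formed and the weakly basic medium should leave C5, the silyl ether and the ester alone.

Step 18
Reactants: 21 (1S,5R,6S)-5-(tert-butyldimethylsilyloxy)-3-(hydroxymethyl)-6-isopropyl-4-oxocyclohex-2-en-1-yl (2E)-2-methylbut-2-enoate; 16 tigloyl chloride
Product: 22 [(3S,4S,5R)-5-(tert-butyldimethylsilyloxy)-4-isopropyl-3-{[(2E)-2-methylbut-2-enoyl]oxy}-6-oxocyclohex-1-en-1-yl]methyl (2E)-2-methylbut-2-enoate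
Conditions: pyridine, CH2Cl2, 0 °C
Reagents that add atoms: none
Why: acylation of the unhindered primary allylic alcohol with the acid chloride and pyridine at 0 °C.

Step 19
Reactants: 22 [(3S,4S,5R)-5-(tert-butyldimethylsilyloxy)-4-isopropyl-3-{[(2E)-2-methylbut-2-enoyl]oxy}-6-oxocyclohex-1-en-1-yl]methyl (2E)-2-methylbut-2-enoate
Product: 23 [(3S,4R,5R)-5-hydroxy-4-isopropyl-3-{[(2E)-2-methylbut-2-enoyl]oxy}-6-oxocyclohex-1-en-1-yl]methyl (2E)-2-methylbut-2-enoate
Conditions: HF·pyridine, pyridine, THF, 0 °C → rt
Reagents that add atoms: none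
Why: fluoride-mediated desilylation driven by the strong Si–F bond under buffered, non-basic conditions, so that the enone, the two allylic esters and the α-ketol should survive without acyl migration, elimination or epimerisation at C5.

**Compound list**

1 | 3-methylbut-2-enal | CC(C)=CC=O | starting material
2 | vinylmagnesium bromide | C=C[Mg]Br | starting material
3 | rac-5-methylhexa-1,4-dien-3-ol | C=CC(O)C=C(C)C | intermediate
4 | 5-methylhexa-1,4-dien-3-one | C=CC(=O)C=C(C)C | intermediate
5 | ethyl 1,3-dithiane-2-carboxylate | CCOC(=O)C1SCCCS1 | starting material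
6 | ethyl 2-(5-methyl-3-oxohex-4-en-1-yl)-1,3-dithiane-2-carboxylate | CCOC(=O)C1(CCC(=O)C=C(C)C)SCCCS1 | intermediate
7 | ethyl 2-[(3R)-3-hydroxy-5-methylhex-4-en-1-yl]-1,3-dithiane-2-carboxylate | CCOC(=O)C1(CC[C@@H](O)C=C(C)C)SCCCS1 | intermediate
8 | ethyl 2-[(3R)-5-methyl-3-(triethylsilyloxy)hex-4-en-1-yl]-1,3-dithiane-2-carboxylate | CCOC(=O)C1(CC[C@@H](O[Si](CC)(CC)CC)C=C(C)C)SCCCS1 | intermediate
9 | 2-[(3R)-5-methyl-3-(triethylsilyloxy)hex-4-en-1-yl]-1,3-dithiane-2-carbaldehyde | O=CC1(CC[C@@H](O[Si](CC)(CC)CC)C=C(C)C)SCCCS1 | intermediate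
10 | (7R,8R,9R)-8-(prop-1-en-2-yl)-9-(triethylsilyloxy)-1,5-dithiaspiro[5.5]undecan-7-ol | C1C[C@@H](O[Si](CC)(CC)CC)[C@H](C(C)=C)[C@@H](O)C12SCCCS2 | intermediate
11 | (7R,8S,9R)-7-(tert-butyldimethylsilyloxy)-8-(prop-1-en-2-yl)-9-(triethylsilyloxy)-1,5-dithiaspiro[5.5]undecane | C1C[C@@H](O[Si](CC)(CC)CC)[C@H](C(C)=C)[C@@H](O[Si](C)(C)C(C)(C)C)C12SCCCS2 | intermediate
12 | (7R,8S,9R)-7-(tert-butyldimethylsilyloxy)-8-isopropyl-9-(triethylsilyloxy)-1,5-dithiaspiro[5.5]undecane | C1C[C@@H](O[Si](CC)(CC)CC)[C@H](C(C)C)[C@@H](O[Si](C)(C)C(C)(C)C)C12SCCCS2 | intermediate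
13 | (7R,8S,9R)-7-(tert-butyldimethylsilyloxy)-8-isopropyl-1,5-dithiaspiro[5.5]undecan-9-ol (C3 hydroxyl equatorial, trans to isopropyl) | C1C[C@@H](O)[C@H](C(C)C)[C@@H](O[Si](C)(C)C(C)(C)C)C12SCCCS2 | intermediate
14 | (7R,8R)-7-(tert-butyldimethylsilyloxy)-8-isopropyl-1,5-dithiaspiro[5.5]undecan-9-one | C1CC(=O)[C@H](C(C)C)[C@@H](O[Si](C)(C)C(C)(C)C)C12SCCCS2 | intermediate
15 | (7R,8S,9S)-7-(tert-butyldimethylsilyloxy)-8-isopropyl-1,5-dithiaspiro[5.5]undecan-9-ol (C3 hydroxyl axial, cis to isopropyl) | C1C[C@H](O)[C@H](C(C)C)[C@@H](O[Si](C)(C)C(C)(C)C)C12SCCCS2 | intermediate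
16 | tigloyl chloride, (2E)-2-methylbut-2-enoyl chloride | C/C=C(\C)C(=O)Cl | starting material
17 | (7R,8S,9S)-7-(tert-butyldimethylsilyloxy)-8-isopropyl-1,5-dithiaspiro[5.5]undecan-9-yl (2E)-2-methylbut-2-enoate | C1C[C@H](OC(=O)/C(C)=C/C)[C@H](C(C)C)[C@@H](O[Si](C)(C)C(C)(C)C)C12SCCCS2 | intermediate
18 | (1S,2S,3R)-3-(tert-butyldimethylsilyloxy)-2-isopropyl-4-oxocyclohexyl (2E)-2-methylbut-2-enoate | C1C[C@H](OC(=O)/C(C)=C/C)[C@H](C(C)C)[C@@H](O[Si](C)(C)C(C)(C)C)C1=O | intermediate
19 | (1S,5R,6S)-5-(tert-butyldimethylsilyloxy)-6-isopropyl-4-(trimethylsilyloxy)cyclohex-3-en-1-yl (2E)-2-methylbut-2-enoate | C1[C@H](OC(=O)/C(C)=C/C)[C@H](C(C)C)[C@@H](O[Si](C)(C)C(C)(C)C)C(O[Si](C)(C)C)=C1 | intermediate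
20 | (1S,5R,6S)-5-(tert-butyldimethylsilyloxy)-6-isopropyl-4-oxocyclohex-2-en-1-yl (2E)-2-methylbut-2-enoate | C1=C[C@H](OC(=O)/C(C)=C/C)[C@H](C(C)C)[C@@H](O[Si](C)(C)C(C)(C)C)C1=O | intermediate
21 | (1S,5R,6S)-5-(tert-butyldimethylsilyloxy)-3-(hydroxymethyl)-6-isopropyl-4-oxocyclohex-2-en-1-yl (2E)-2-methylbut-2-enoate | OCC1=C[C@H](OC(=O)/C(C)=C/C)[C@H](C(C)C)[C@@H](O[Si](C)(C)C(C)(C)C)C1=O | intermediate
22 | [(3S,4S,5R)-5-(tert-butyldimethylsilyloxy)-4-isopropyl-3-{[(2E)-2-methylbut-2-enoyl]oxy}-6-oxocyclohex-1-en-1-yl]methyl (2E)-2-methylbut-2-enoate | C/C=C(\C)C(=O)OCC1=C[C@H](OC(=O)/C(C)=C/C)[C@H](C(C)C)[C@@H](O[Si](C)(C)C(C)(C)C)C1=O | intermediate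
23 | [(3S,4R,5R)-5-hydroxy-4-isopropyl-3-{[(2E)-2-methylbut-2-enoyl]oxy}-6-oxocyclohex-1-en-1-yl]methyl (2E)-2-methylbut-2-enoate | C/C=C(\C)C(=O)OCC1=C[C@H](OC(=O)/C(C)=C/C)[C@H](C(C)C)[C@@H](O)C1=O | target

**Step count and risks**

Total step count: 19. Longest linear sequence: 19 steps (1 → 23); compounds 2, 5 and 16 enter as reaction partners.

Steps most likely to fail:

1. Step 7. Part of the material may close through a transition state in which the complexed carbonyl oxygen is axial, so that the trans relationship between C4 and C5 is lost and the C5-epimeric carbinol accompanies 10. The fallback sets out from 10 (as obtained, mixed with its C5 epimer) and comes back at 12; it fixes C5 after the ring closure instead of in it. Diimide reduction of the mixture (NBSH, Et3N, CH2Cl2) would give the isopropyl carbinol F1 and its C5 epimer F2. Dess–Martin oxidation would converge both on the α-dithianyl ketone F3. Sodium borohydride (MeOH, −40 °C), adding axially and anti to the axial C–S bond, should return F1 alone, and TBSOTf/2,6-lutidine would then give 12.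

2. Step 17. Turnover of the amine-catalysed addition–aldol–elimination sequence may be too slow on the substituted enone, so that base-mediated loss of the γ-acyloxy group and aromatisation overtake hydroxymethylation. The fallback sets out from 20 and comes back at 21; it replaces the catalytic sequence by two stoichiometric, irreversible steps. α-Iodination (I2, pyridine, CH2Cl2, 0 °C) would give the 2-iodoenone F4, and Stille coupling with (tributylstannyl)methanol (Pd2(dba)3, AsPh3, CuI, NMP, rt to 40 °C) should give 21; the mild arsine conditions are chosen so that the allylic tiglate is not ionised.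

3. Step 3. Base-initiated oligomerisation of the cross-conjugated dienone 4, and its loss on handling, may compete with the Michael addition. The fallback sets out from 5 and comes back at 6, without passing through 3 and 4. Conjugate addition of 5 to N-methoxy-N-methylacrylamide (t-BuOK cat., THF) would give the Weinreb amide F5. 2-Methylprop-1-enylmagnesium bromide (THF, −20 → 0 °C) should then add once to the amide, through the chelated tetrahedral intermediate and in preference to the neopentyl-type ethyl ester, to give 6 on work-up.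

Further compounds
F1 | step 7 | (7R,8R,9R)-8-isopropyl-9-(triethylsilyloxy)-1,5-dithiaspiro[5.5]undecan-7-ol | C1C[C@@H](O[Si](CC)(CC)CC)[C@H](C(C)C)[C@@H](O)C12SCCCS2
F2 | step 7 | (7S,8R,9R)-8-isopropyl-9-(triethylsilyloxy)-1,5-dithiaspiro[5.5]undecan-7-ol (C5 epimer of F1) | C1C[C@@H](O[Si](CC)(CC)CC)[C@H](C(C)C)[C@H](O)C12SCCCS2
F3 | step 7 | (8S,9R)-8-isopropyl-9-(triethylsilyloxy)-1,5-dithiaspiro[5.5]undecan-7-one | C1C[C@@H](O[Si](CC)(CC)CC)[C@H](C(C)C)C(=O)C12SCCCS2
F4 | step 17 | (1R,5R,6S)-5-(tert-butyldimethylsilyloxy)-3-iodo-6-isopropyl-4-oxocyclohex-2-en-1-yl (2E)-2-methylbut-2-enoate (same spatial arrangement as 20) | IC1=C[C@H](OC(=O)/C(C)=C/C)[C@H](C(C)C)[C@@H](O[Si](C)(C)C(C)(C)C)C1=O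
F5 | step 3 | ethyl 2-{3-[methoxy(methyl)amino]-3-oxopropyl}-1,3-dithiane-2-carboxylate | CCOC(=O)C1(CCC(=O)N(C)OC)SCCCS1
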